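**Retrosynthetic overview**

1. The 14-membered lactone is closed last at its C–O bond: a tert-butyl 3,5-dioxo ester loses tert-butanol on heating and the resulting acylketene is captured by the dienyl carbinol.
2. The tricarbonyl arm comes from a decalin aldehyde (γ-aldol of a β-keto ester dianion, then oxidation); the (Z,Z)-diene comes from a (Z)-enyne (Wittig with an ynal, late zinc semi-reduction).
3. Rings B and A form together in one step: an endo intramolecular Diels–Alder reaction of an (E)-enal onto an (E,E)-diene, set off in the same flask by a vinylogous Mukaiyama aldol. A methyl stereocentre in the tether fixes the diene face and is then erased by dehydration to the ring A alkene.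
4. The cycloaddition precursor comes from Negishi coupling of a β-zincio ester with a dienyl iodide (oxidation–Wittig, then Takai).
5. Ring order: B and A (step 9), then the macrolactone (step 15). Stereochemical sources: (R)-but-3-yn-2-ol, (R)-3-bromo-2-methylpropan-1-ol and methyl (S)-3-bromo-2-methylpropanoate.

Assumption: the enolised 1,3-diketone/β-keto-lactone unit equilibrates freely (enol geometry and the methyl-bearing C2), so the product is written in the enol form of the given SMILES and its C2 epimer is taken to be the one favoured at equilibrium.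

**Route**

Step 1
Reactants: 1 (2R)-but-3-yn-2-ol
Product: 2 tert-butyl{[(2R)-but-3-yn-2-yl]oxy}dimethylsilane
Conditions: TBSCl, imidazole, CH2Cl2, 0 → 23 °C
Reagents that add atoms: tert-butyldimethylsilyl chloride, CC(C)(C)[Si](C)(C)Cl
Why: O-Silylation masks the carbinol that will become the lactone oxygen through the two later oxidations and leaves the purchased stereocentre untouched.

Step 2
Reactants: 2 tert-butyl{[(2R)-but-3-yn-2-yl]oxy}dimethylsilane
Product: 4 (4R)-4-[(tert-butyldimethylsilyl)oxy]pent-2-ynal, via lithium acetylide 3 (not isolated)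
Conditions: n-BuLi, THF, −78 °C; then DMF, −78 → 0 °C; then aq. KH2PO4
Reagents that add atoms: N,N-dimethylformamide, CN(C)C=O
Why: Formylation of the lithium acetylide with DMF (released as the ynal on buffered quench) adds the aldehyde carbon without affecting the silyloxy stereocentre.

Step 3
Reactants: 5 (2R)-3-bromo-2-methylpropan-1-ol
Product: 6 [(2R)-3-hydroxy-2-methylpropyl]triphenylphosphonium bromide
Conditions: PPh3, MeCN, 82 °C
Reagents that add atoms: triphenylphosphine, c1ccc(cc1)P(c1ccccc1)c1ccccc1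
Why: SN2 alkylation of triphenylphosphine by the primary bromide gives the Wittig salt, and the neighbouring purchased stereocentre (the future C-methyl centre next to ring B) is not involved.

Step 4
Reactants: 6 [(2R)-3-hydroxy-2-methylpropyl]triphenylphosphonium bromide; 4 (4R)-4-[(tert-butyldimethylsilyl)oxy]pent-2-ynal
Product: 8 (2S,3Z,7R)-7-[(tert-butyldimethylsilyl)oxy]-2-methyloct-3-en-5-yn-1-ol, via oxido ylide 7 (not isolated)
Conditions: NaN(SiMe3)2 (2.1 equiv), THF, −78 → 0 °C; then 4, −78 → 23 °C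
Reagents that add atoms: none
Why: Wittig olefination with a non-stabilised ylide under lithium-free conditions gives the (Z)-enyne kinetically and links the two purchased stereocentres, neither of which is touched.

Step 5
Reactants: 8 (2S,3Z,7R)-7-[(tert-butyldimethylsilyl)oxy]-2-methyloct-3-en-5-yn-1-ol
Product: 10 (2E,4S,5Z,9R)-9-[(tert-butyldimethylsilyl)oxy]-4-methyldeca-2,5-dien-7-ynal, via enynal 9 (not isolated)
Conditions: Dess–Martin periodinane, pyridine, CH2Cl2, 0 °C; then Ph3P=CHCHO, 23 → 40 °C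
Reagents that add atoms: (triphenylphosphoranylidene)acetaldehyde, O=CC=P(c1ccccc1)(c1ccccc1)c1ccccc1
Why: Dess–Martin oxidation followed in the same flask by Wittig olefination with a stabilised ylide converts the epimerisable β,γ-unsaturated aldehyde at once into the (E)-enal, so the doubly allylic stereocentre is never exposed to base.

Step 6
Reactants: 10 (2E,4S,5Z,9R)-9-[(tert-butyldimethylsilyl)oxy]-4-methyldeca-2,5-dien-7-ynal
Product: 11 tert-butyl{[(2R,5Z,7R,8E,10E)-11-iodo-7-methylundeca-5,8,10-trien-3-yn-2-yl]oxy}dimethylsilane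
Conditions: CrCl2, CHI3, THF–1,4-dioxane, 0 → 23 °C
Reagents that add atoms: iodoform, IC(I)I
Why: Takai iodo-olefination (a gem-dichromium species made from CHI3 adds to the aldehyde and eliminates) gives the (E,E)-dienyl iodide under non-basic conditions that spare the stereocentre.

Step 7
Reactants: 12 methyl (2S)-3-bromo-2-methylpropanoate; 11 tert-butyl{[(2R,5Z,7R,8E,10E)-11-iodo-7-methylundeca-5,8,10-trien-3-yn-2-yl]oxy}dimethylsilane
Product: 14 methyl (2R,4E,6E,8R,9Z,13R)-13-[(tert-butyldimethylsilyl)oxy]-2,8-dimethyltetradeca-4,6,9-trien-11-ynoate, via alkylzinc bromide 13 (not isolated)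
Conditions: Zn dust, LiCl, THF, 40 °C; then 11, Pd2(dba)3, SPhos, 23 °C
Reagents that add atoms: none
Why: Negishi cross-coupling of the configurationally stable β-zincio ester (zinc insertion into the primary C–Br bond) with the dienyl iodide retains the diene geometry and brings in the purchased methyl stereocentre that will steer the cycloaddition.

Step 8
Reactants: 14 methyl (2R,4E,6E,8R,9Z,13R)-13-[(tert-butyldimethylsilyl)oxy]-2,8-dimethyltetradeca-4,6,9-trien-11-ynoate
Product: 15 (2R,4E,6E,8R,9Z,13R)-13-[(tert-butyldimethylsilyl)oxy]-2,8-dimethyltetradeca-4,6,9-trien-11-ynal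
Conditions: i-Bu2AlH, CH2Cl2, −78 °C; then H2O
Reagents that add atoms: none
Why: Partial reduction of the ester with i-Bu2AlH at −78 °C stops at the tetrahedral aluminium acetal, which releases the α-methyl aldehyde on work-up without epimerisation.

Step 9
Reactants: 15 (2R,4E,6E,8R,9Z,13R)-13-[(tert-butyldimethylsilyl)oxy]-2,8-dimethyltetradeca-4,6,9-trien-11-ynal; 16 [(1E)-buta-1,3-dien-1-yloxy]trimethylsilane
Product: 18 (1R,2R,4aR,6R,7R,8aS)-2-{(2S,3Z,7R)-7-[(tert-butyldimethylsilyl)oxy]oct-3-en-5-yn-2-yl}-7-hydroxy-6-methyl-1,2,4a,5,6,7,8,8a-octahydronaphthalene-1-carbaldehyde, via hydroxy trienal 17 (not isolated)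
Conditions: BF3·OEt2 (2.5 equiv), CH2Cl2, −78 °C; then −78 → 0 °C
Reagents that add atoms: none
Why: A vinylogous Mukaiyama aldol addition (γ-attack of the siloxydiene, Felkin–Anh sense at the α-methyl aldehyde) builds the (E)-enal, and the same Lewis acid then drives an endo intramolecular Diels–Alder reaction through a chair-like tether in which the purchased methyl centre and the new O-substituent sit equatorial, which fixes the diene face, while the (E,E)-diene, the (E)-dienophile and the endo mode fix the trans ring fusion and the cis 1,2-relationship of the four new ring stereocentres.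

Step 10
Reactants: 18 (1R,2R,4aR,6R,7R,8aS)-2-{(2S,3Z,7R)-7-[(tert-butyldimethylsilyl)oxy]oct-3-en-5-yn-2-yl}-7-hydroxy-6-methyl-1,2,4a,5,6,7,8,8a-octahydronaphthalene-1-carbaldehyde
Product: 19 (1R,2R,4aR,8aS)-2-{(2S,3Z,7R)-7-[(tert-butyldimethylsilyl)oxy]oct-3-en-5-yn-2-yl}-6-methyl-1,2,4a,5,8,8a-hexahydronaphthalene-1-carbaldehyde
Conditions: Burgess reagent, PhH, 50 °C
Reagents that add atoms: none
Why: Burgess dehydration (syn-elimination through the sulfamate ester) removes the equatorial hydroxyl together with the cis axial hydrogen on the methyl-bearing carbon, giving the more substituted 6,7-alkene of ring A and erasing the two temporary stereocentres.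

Step 11
Reactants: 19 (1R,2R,4aR,8aS)-2-{(2S,3Z,7R)-7-[(tert-butyldimethylsilyl)oxy]oct-3-en-5-yn-2-yl}-6-methyl-1,2,4a,5,8,8a-hexahydronaphthalene-1-carbaldehyde; 20 tert-butyl 2-methyl-3-oxobutanoate
Product: 22 tert-butyl 5-[(1R,2R,4aR,8aS)-2-{(2S,3Z,7R)-7-[(tert-butyldimethylsilyl)oxy]oct-3-en-5-yn-2-yl}-6-methyl-1,2,4a,5,8,8a-hexahydronaphthalen-1-yl]-5-hydroxy-2-methyl-3-oxopentanoate, via dilithium dianion 21 (not isolated)
Conditions: 20, LiN(i-Pr)2 (2.1 equiv), THF, 0 °C; then 19, −78 °C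
Reagents that add atoms: none
Why: Aldol addition of the β-keto ester dianion through its terminal (γ) carbon to the aldehyde appends the ketoester arm, and the mixture at the new carbinol and at C2 is of no consequence because the former is oxidised next and the latter equilibrates at the end.

Step 12
Reactants: 22 tert-butyl 5-[(1R,2R,4aR,8aS)-2-{(2S,3Z,7R)-7-[(tert-butyldimethylsilyl)oxy]oct-3-en-5-yn-2-yl}-6-methyl-1,2,4a,5,8,8a-hexahydronaphthalen-1-yl]-5-hydroxy-2-methyl-3-oxopentanoate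
Product: 23 tert-butyl 5-[(1R,2R,4aR,8aS)-2-{(2S,3Z,7R)-7-[(tert-butyldimethylsilyl)oxy]oct-3-en-5-yn-2-yl}-6-methyl-1,2,4a,5,8,8a-hexahydronaphthalen-1-yl]-2-methyl-3,5-dioxopentanoate
Conditions: Dess–Martin periodinane, CH2Cl2, 23 °C
Reagents that add atoms: none
Why: Dess–Martin oxidation turns the β-hydroxy ketone into the (enolised) 1,3-diketone while the silyl ether shields the other secondary carbinol.

Step 13
Reactants: 23 tert-butyl 5-[(1R,2R,4aR,8aS)-2-{(2S,3Z,7R)-7-[(tert-butyldimethylsilyl)oxy]oct-3-en-5-yn-2-yl}-6-methyl-1,2,4a,5,8,8a-hexahydronaphthalen-1-yl]-2-methyl-3,5-dioxopentanoate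
Product: 24 tert-butyl 5-[(1R,2R,4aR,8aS)-2-{(2S,3Z,7R)-7-hydroxyoct-3-en-5-yn-2-yl}-6-methyl-1,2,4a,5,8,8a-hexahydronaphthalen-1-yl]-2-methyl-3,5-dioxopentanoate
Conditions: HF·pyridine, pyridine, THF, 0 → 23 °C
Reagents that add atoms: none
Why: Desilylation with buffered HF·pyridine (Si–F bond formation) frees the propargylic alcohol with retention of its configuration.

Step 14
Reactants: 24 tert-butyl 5-[(1R,2R,4aR,8aS)-2-{(2S,3Z,7R)-7-hydroxyoct-3-en-5-yn-2-yl}-6-methyl-1,2,4a,5,8,8a-hexahydronaphthalen-1-yl]-2-methyl-3,5-dioxopentanoate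
Product: 25 tert-butyl 5-[(1R,2R,4aR,8aS)-2-{(2S,3Z,5Z,7R)-7-hydroxyocta-3,5-dien-2-yl}-6-methyl-1,2,4a,5,8,8a-hexahydronaphthalen-1-yl]-2-methyl-3,5-dioxopentanoate
Conditions: Zn dust activated with Cu(OAc)2 and AgNO3, MeOH–H2O (1:1), 45 °C
Reagents that add atoms: none
Why: Semi-reduction of the conjugated enyne with activated zinc (cis delivery of two hydrogens, assisted by the propargylic hydroxyl) gives the second (Z)-alkene and hence the (Z,Z)-diene without touching the other double bonds.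

Step 15
Reactants: 25 tert-butyl 5-[(1R,2R,4aR,8aS)-2-{(2S,3Z,5Z,7R)-7-hydroxyocta-3,5-dien-2-yl}-6-methyl-1,2,4a,5,8,8a-hexahydronaphthalen-1-yl]-2-methyl-3,5-dioxopentanoate
Product: 28 CNP0360406.1, via acylketene 26 (not isolated), via C2-epimeric macrolactone 27 (not isolated)
Conditions: PhMe (1 mM), 110 °C, slow addition; then DBU (0.1 equiv), 23 °C
Reagents that add atoms: none
Why: Thermal loss of tert-butanol from the β-keto ester gives an acylketene that adds the remote secondary alcohol (retention at the carbinol) to close the 14-membered lactone under high dilution, and the methyl-bearing carbon between the two carbonyls then equilibrates through its enol to the epimer favoured by the stereocentres of the rigid tricycle.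

**Compound list**

1 | (2R)-but-3-yn-2-ol | C#C[C@@H](C)O | starting material
2 | tert-butyl{[(2R)-but-3-yn-2-yl]oxy}dimethylsilane | C#C[C@@H](C)O[Si](C)(C)C(C)(C)C | intermediate
3 | {(3R)-3-[(tert-butyldimethylsilyl)oxy]but-1-yn-1-yl}lithium | [Li]C#C[C@@H](C)O[Si](C)(C)C(C)(C)C | intermediate
4 | (4R)-4-[(tert-butyldimethylsilyl)oxy]pent-2-ynal | O=CC#C[C@@H](C)O[Si](C)(C)C(C)(C)C | intermediate
5 | (2R)-3-bromo-2-methylpropan-1-ol | BrC[C@H](C)CO | starting material
6 | [(2R)-3-hydroxy-2-methylpropyl]triphenylphosphonium bromide | OC[C@@H](C)C[P+](c1ccccc1)(c1ccccc1)c1ccccc1.[Br-] | intermediate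
7 | sodium (2R)-2-methyl-3-(triphenylphosphoranylidene)propan-1-olate | [Na+].[O-]C[C@@H](C)C=P(c1ccccc1)(c1ccccc1)c1ccccc1 | intermediate
8 | (2S,3Z,7R)-7-[(tert-butyldimethylsilyl)oxy]-2-methyloct-3-en-5-yn-1-ol | OC[C@@H](C)/C=C\C#C[C@@H](C)O[Si](C)(C)C(C)(C)C | intermediate
9 | (2S,3Z,7R)-7-[(tert-butyldimethylsilyl)oxy]-2-methyloct-3-en-5-ynal | O=C[C@@H](C)/C=C\C#C[C@@H](C)O[Si](C)(C)C(C)(C)C | intermediate
10 | (2E,4S,5Z,9R)-9-[(tert-butyldimethylsilyl)oxy]-4-methyldeca-2,5-dien-7-ynal | O=C/C=C/[C@@H](C)/C=C\C#C[C@@H](C)O[Si](C)(C)C(C)(C)C | intermediate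
11 | tert-butyl{[(2R,5Z,7R,8E,10E)-11-iodo-7-methylundeca-5,8,10-trien-3-yn-2-yl]oxy}dimethylsilane | I/C=C/C=C/[C@@H](C)/C=C\C#C[C@@H](C)O[Si](C)(C)C(C)(C)C | intermediate
12 | methyl (2S)-3-bromo-2-methylpropanoate | COC(=O)[C@H](C)CBr | starting material
13 | bromo[(2S)-3-methoxy-2-methyl-3-oxopropyl]zinc | COC(=O)[C@H](C)C[Zn]Br | intermediate
14 | methyl (2R,4E,6E,8R,9Z,13R)-13-[(tert-butyldimethylsilyl)oxy]-2,8-dimethyltetradeca-4,6,9-trien-11-ynoate | COC(=O)[C@H](C)C/C=C/C=C/[C@@H](C)/C=C\C#C[C@@H](C)O[Si](C)(C)C(C)(C)C | intermediate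
15 | (2R,4E,6E,8R,9Z,13R)-13-[(tert-butyldimethylsilyl)oxy]-2,8-dimethyltetradeca-4,6,9-trien-11-ynal | O=C[C@H](C)C/C=C/C=C/[C@@H](C)/C=C\C#C[C@@H](C)O[Si](C)(C)C(C)(C)C | intermediate
16 | [(1E)-buta-1,3-dien-1-yloxy]trimethylsilane | C=C/C=C/O[Si](C)(C)C | starting material
17 | (2E,5R,6R,8E,10E,12R,13Z,17R)-17-[(tert-butyldimethylsilyl)oxy]-5-hydroxy-6,12-dimethyloctadeca-2,8,10,13-tetraen-15-ynal | O=C/C=C/C[C@@H](O)[C@H](C)C/C=C/C=C/[C@@H](C)/C=C\C#C[C@@H](C)O[Si](C)(C)C(C)(C)C | intermediate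
18 | (1R,2R,4aR,6R,7R,8aS)-2-{(2S,3Z,7R)-7-[(tert-butyldimethylsilyl)oxy]oct-3-en-5-yn-2-yl}-7-hydroxy-6-methyl-1,2,4a,5,6,7,8,8a-octahydronaphthalene-1-carbaldehyde | C[C@H]1[C@H](O)C[C@@H]2[C@@H](C=O)[C@@H]([C@@H](C)/C=C\C#C[C@@H](C)O[Si](C)(C)C(C)(C)C)C=C[C@H]2C1 | intermediate
19 | (1R,2R,4aR,8aS)-2-{(2S,3Z,7R)-7-[(tert-butyldimethylsilyl)oxy]oct-3-en-5-yn-2-yl}-6-methyl-1,2,4a,5,8,8a-hexahydronaphthalene-1-carbaldehyde | CC1=CC[C@@H]2[C@@H](C=O)[C@@H]([C@@H](C)/C=C\C#C[C@@H](C)O[Si](C)(C)C(C)(C)C)C=C[C@H]2C1 | intermediate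
20 | tert-butyl 2-methyl-3-oxobutanoate | CC(=O)C(C)C(=O)OC(C)(C)C | starting material
21 | dilithium 1-tert-butoxy-2-methylbuta-1,3-diene-1,3-diolate | [Li+].[Li+].C=C([O-])C(C)=C([O-])OC(C)(C)C | intermediate
22 | tert-butyl 5-[(1R,2R,4aR,8aS)-2-{(2S,3Z,7R)-7-[(tert-butyldimethylsilyl)oxy]oct-3-en-5-yn-2-yl}-6-methyl-1,2,4a,5,8,8a-hexahydronaphthalen-1-yl]-5-hydroxy-2-methyl-3-oxopentanoate (epimers at C2 and C5) | CC1=CC[C@@H]2[C@@H](C(O)CC(=O)C(C)C(=O)OC(C)(C)C)[C@@H]([C@@H](C)/C=C\C#C[C@@H](C)O[Si](C)(C)C(C)(C)C)C=C[C@H]2C1 | intermediate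
23 | tert-butyl 5-[(1R,2R,4aR,8aS)-2-{(2S,3Z,7R)-7-[(tert-butyldimethylsilyl)oxy]oct-3-en-5-yn-2-yl}-6-methyl-1,2,4a,5,8,8a-hexahydronaphthalen-1-yl]-2-methyl-3,5-dioxopentanoate (enolised; drawn as the diketone) | CC1=CC[C@@H]2[C@@H](C(=O)CC(=O)C(C)C(=O)OC(C)(C)C)[C@@H]([C@@H](C)/C=C\C#C[C@@H](C)O[Si](C)(C)C(C)(C)C)C=C[C@H]2C1 | intermediate
24 | tert-butyl 5-[(1R,2R,4aR,8aS)-2-{(2S,3Z,7R)-7-hydroxyoct-3-en-5-yn-2-yl}-6-methyl-1,2,4a,5,8,8a-hexahydronaphthalen-1-yl]-2-methyl-3,5-dioxopentanoate | CC1=CC[C@@H]2[C@@H](C(=O)CC(=O)C(C)C(=O)OC(C)(C)C)[C@@H]([C@@H](C)/C=C\C#C[C@@H](C)O)C=C[C@H]2C1 | intermediate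
25 | tert-butyl 5-[(1R,2R,4aR,8aS)-2-{(2S,3Z,5Z,7R)-7-hydroxyocta-3,5-dien-2-yl}-6-methyl-1,2,4a,5,8,8a-hexahydronaphthalen-1-yl]-2-methyl-3,5-dioxopentanoate | CC1=CC[C@@H]2[C@@H](C(=O)CC(=O)C(C)C(=O)OC(C)(C)C)[C@@H]([C@@H](C)/C=C\C=C/[C@@H](C)O)C=C[C@H]2C1 | intermediate
26 | 5-[(1R,2R,4aR,8aS)-2-{(2S,3Z,5Z,7R)-7-hydroxyocta-3,5-dien-2-yl}-6-methyl-1,2,4a,5,8,8a-hexahydronaphthalen-1-yl]-2-methylpent-1-ene-1,3,5-trione (acylketene) | CC1=CC[C@@H]2[C@@H](C(=O)CC(=O)C(C)=C=O)[C@@H]([C@@H](C)/C=C\C=C/[C@@H](C)O)C=C[C@H]2C1 | intermediate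
27 | C2 epimer of 28 (opposite configuration at the methyl-bearing carbon between ketone and lactone carbonyl) | CC1=CC[C@@H]2[C@H]3/C(O)=C\C(=O)[C@@H](C)C(=O)O[C@H](C)/C=C\C=C/[C@H](C)[C@H]3C=C[C@H]2C1 | intermediate
28 | CNP0360406.1 (tricyclic 14-membered enolised β-keto lactone, stereocentres as in the given SMILES) | CC1=CC[C@@H]2[C@H]3/C(O)=C\C(=O)[C@H](C)C(=O)O[C@H](C)/C=C\C=C/[C@H](C)[C@H]3C=C[C@H]2C1 | target

**Step count and risks**

Total step count: 15. Longest linear sequence: 14 steps (1 → 2 → 4 → 8 → 10 → 11 → 14 → 15 → 18 → 19 → 22 → 23 → 24 → 25 → 28).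

The three steps most likely to fail:

Step 15, the ring closure. The acylketene 26 can also be captured by the enol oxygen of its own 1,3-diketone to give a 4-hydroxy-2-pyranone, and the 14-membered closure has to win against that six-membered one. The C2 ratio also rests on the macrocycle preferring the drawn epimer. The fallback sets out from 22 and comes back at 28; it closes the ring while C5 is still a protected alcohol, so no enolised diketone is present at the ketene stage. The carbinol of 22 is converted into 4-methoxybenzyl ether F4 (4-methoxybenzyl trichloroacetimidate, cat. CF3SO3H). HF·pyridine then gives propargylic alcohol F5, and activated zinc gives (Z,Z)-dienol F6. Thermolysis in dilute toluene gives the protected macrolactone F7, DDQ in wet CH2Cl2 releases the hydroxy keto macrolactone F8, and Dess–Martin oxidation followed by DBU equilibration gives 28.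

Step 10, the dehydration. The syn-elimination can also take the axial hydrogen on C8 and give the 7,8-alkene instead of the 6,7-alkene, and the minor aldol epimer of 18 (axial hydroxyl) can only eliminate that way. The fallback sets out from 18 and comes back at 19; it changes from syn- to anti-elimination. PPh3, I2 and imidazole replace the equatorial hydroxyl with inversion to give the axial iodide F3. Its E2 reaction with DBU in toluene at 80 °C uses the anti-periplanar axial hydrogen on the methyl-bearing carbon and gives 19 as the more substituted alkene.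

Step 9, the tandem aldol/cycloaddition. The siloxydiene can add a second time to the enal that is formed or react with it as a diene, BF3 may not tolerate the silyl ether and the diene long enough for the cycloaddition, and the minor anti-Felkin aldol epimer cyclises with lower face selectivity. The fallback sets out from 15 and comes back at 18; it separates the two events and takes the free alkoxide out of the cycloaddition. The aldol is run alone (BF3·OEt2, −78 °C, cold quench), 17 is isolated and its major epimer is silylated (Et3SiCl, imidazole) to the triethylsilyl ether F1. Me2AlCl (−78 → −20 °C) then effects the intramolecular Diels–Alder reaction to the silyl-protected decalin F2, and PPTS in MeOH removes the triethylsilyl group selectively to give 18.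

Further compounds
F1 | step 9 | (2E,5R,6R,8E,10E,12R,13Z,17R)-17-[(tert-butyldimethylsilyl)oxy]-6,12-dimethyl-5-[(triethylsilyl)oxy]octadeca-2,8,10,13-tetraen-15-ynal | O=C/C=C/C[C@@H](O[Si](CC)(CC)CC)[C@H](C)C/C=C/C=C/[C@@H](C)/C=C\C#C[C@@H](C)O[Si](C)(C)C(C)(C)C
F2 | step 9 | (1R,2R,4aR,6R,7R,8aS)-2-{(2S,3Z,7R)-7-[(tert-butyldimethylsilyl)oxy]oct-3-en-5-yn-2-yl}-6-methyl-7-[(triethylsilyl)oxy]-1,2,4a,5,6,7,8,8a-octahydronaphthalene-1-carbaldehyde | C[C@H]1[C@H](O[Si](CC)(CC)CC)C[C@@H]2[C@@H](C=O)[C@@H]([C@@H](C)/C=C\C#C[C@@H](C)O[Si](C)(C)C(C)(C)C)C=C[C@H]2C1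
F3 | step 10 | (1R,2R,4aR,6R,7S,8aS)-2-{(2S,3Z,7R)-7-[(tert-butyldimethylsilyl)oxy]oct-3-en-5-yn-2-yl}-7-iodo-6-methyl-1,2,4a,5,6,7,8,8a-octahydronaphthalene-1-carbaldehyde | C[C@H]1[C@@H](I)C[C@@H]2[C@@H](C=O)[C@@H]([C@@H](C)/C=C\C#C[C@@H](C)O[Si](C)(C)C(C)(C)C)C=C[C@H]2C1
F4 | step 15 | tert-butyl 5-[(1R,2R,4aR,8aS)-2-{(2S,3Z,7R)-7-[(tert-butyldimethylsilyl)oxy]oct-3-en-5-yn-2-yl}-6-methyl-1,2,4a,5,8,8a-hexahydronaphthalen-1-yl]-5-[(4-methoxybenzyl)oxy]-2-methyl-3-oxopentanoate | CC1=CC[C@@H]2[C@@H](C(OCc3ccc(OC)cc3)CC(=O)C(C)C(=O)OC(C)(C)C)[C@@H]([C@@H](C)/C=C\C#C[C@@H](C)O[Si](C)(C)C(C)(C)C)C=C[C@H]2C1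
F5 | step 15 | tert-butyl 5-[(1R,2R,4aR,8aS)-2-{(2S,3Z,7R)-7-hydroxyoct-3-en-5-yn-2-yl}-6-methyl-1,2,4a,5,8,8a-hexahydronaphthalen-1-yl]-5-[(4-methoxybenzyl)oxy]-2-methyl-3-oxopentanoate | CC1=CC[C@@H]2[C@@H](C(OCc3ccc(OC)cc3)CC(=O)C(C)C(=O)OC(C)(C)C)[C@@H]([C@@H](C)/C=C\C#C[C@@H](C)O)C=C[C@H]2C1
F6 | step 15 | tert-butyl 5-[(1R,2R,4aR,8aS)-2-{(2S,3Z,5Z,7R)-7-hydroxyocta-3,5-dien-2-yl}-6-methyl-1,2,4a,5,8,8a-hexahydronaphthalen-1-yl]-5-[(4-methoxybenzyl)oxy]-2-methyl-3-oxopentanoate | CC1=CC[C@@H]2[C@@H](C(OCc3ccc(OC)cc3)CC(=O)C(C)C(=O)OC(C)(C)C)[C@@H]([C@@H](C)/C=C\C=C/[C@@H](C)O)C=C[C@H]2C1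
F7 | step 15 | 14-membered 3-oxo macrolactone of the target skeleton carrying a 4-methoxybenzyl ether at C5 (in place of the enolised C5 ketone) | CC1=CC[C@@H]2[C@H]3C(OCc4ccc(OC)cc4)CC(=O)C(C)C(=O)O[C@H](C)/C=C\C=C/[C@H](C)[C@H]3C=C[C@H]2C1
F8 | step 15 | 14-membered 5-hydroxy-3-oxo macrolactone of the target skeleton | CC1=CC[C@@H]2[C@H]3C(O)CC(=O)C(C)C(=O)O[C@H](C)/C=C\C=C/[C@H](C)[C@H]3C=C[C@H]2C1
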